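**Retrosynthetic overview**
1. Acid 27 comes from primary alcohol 25 (oxidation at C1); the C8–C18 tail comes from a farnesyl Wittig reaction on the C7 aldehyde 19, then diimide saturation of C7=C8.
2. Feature used: in the 1,2-dioxane ring (O1, O2, C3–C6) the O1–C6 bond ends at the quaternary ring carbon C6, which carries a methyl group and the exocyclic CH2 C7. This is the pattern of a 2-methyl-2-alkyloxirane (C6, C7, O) opened at its tertiary carbon.
3. The only ring is formed once: dioxane 18 from hydroperoxy epoxide 17, by acid-mediated 6-exo attack of the C3 hydroperoxide on C6 with inversion (O1–C6 bond, C7 released as CH2OH).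
4. 17 comes from epoxy mesylate 16 (SN2 at C3 by HOO−, inversion), which comes from the Evans syn-aldol adduct 10 (C2, C3); the oxirane is rebuilt from an acetonide-masked 1,2-diol only after C3 is mesylated.
5. C6 comes from (R)-2-methylglycidol 1, opened at its ring CH2 by allylmagnesium bromide 2; ozonolysis then gives aldehyde 6.

Key step: step 11

Numbering used throughout: C1 = carboxyl carbon, C2 = CH(CH3), C3–C6 = ring carbons (O2 on C3, O1 on C6), C7–C18 = chain.

Assumption: both enantiomers of 2-methylglycidol are commercial. The (R)-enantiomer is used because the allyl group enters at the ring CH2 and the oxirane is later rebuilt on the former CH2OH carbon, which makes the oxirane of 16 and 17 (S).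

**Route**

Step 1
Reactants: 1 (R)-2-methylglycidol; 2 allylmagnesium bromide
Product: 3 (2S)-2-methylhex-5-ene-1,2-diol
Conditions: CH2=CHCH2MgBr (3 equiv), CuI (10 mol%), THF, −30 → 0 °C; aq. NH4Cl
Reagents that add atoms: none
Why: Copper-catalysed Grignard opening of an epoxide (SN2) takes place at the unsubstituted ring CH2 of the 2,2-disubstituted oxirane, so the tertiary C–O bond is untouched and the quaternary stereocentre (C6 of the target) is carried over unchanged from the chiral pool; a Payne shift of the intermediate alkoxide would return the same enantiomer.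

Step 2
Reactants: 3 (2S)-2-methylhex-5-ene-1,2-diol
Product: 4 (4S)-4-(but-3-en-1-yl)-2,2,4-trimethyl-1,3-dioxolane
Conditions: 2,2-dimethoxypropane, PPTS (cat.), CH2Cl2, rt
Reagents that add atoms: 2,2-dimethoxypropane COC(C)(C)OC
Why: Acid-catalysed acetonide formation masks the diol that later becomes the oxirane, because an oxirane carried through the aldol stage would be opened (5-exo) by the free C3 hydroxyl to a tetrahydrofuran; no stereocentre is touched.

Step 3
Reactants: 4 (4S)-4-(but-3-en-1-yl)-2,2,4-trimethyl-1,3-dioxolane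
Product: 6 3-[(4S)-2,2,4-trimethyl-1,3-dioxolan-4-yl]propanal, via secondary ozonide 5 (not isolated)
Conditions: O3, CH2Cl2, −78 °C; then PPh3, −78 °C → rt
Reagents that add atoms: ozone [O-][O+]=O
Why: Ozonolysis with reductive work-up cleaves the only C=C bond to the C3 aldehyde under neutral conditions that leave the acetonide and the stereocentre alone.

Step 4
Reactants: 6 3-[(4S)-2,2,4-trimethyl-1,3-dioxolan-4-yl]propanal; 7 (S)-4-benzyl-3-propanoyl-1,3-oxazolidin-2-one
Product: 10 (4S)-4-benzyl-3-{(2S,3R)-3-hydroxy-2-methyl-5-[(4S)-2,2,4-trimethyl-1,3-dioxolan-4-yl]pentanoyl}-1,3-oxazolidin-2-one, via Z-dibutylboron enolate 8 (not isolated), via dibutylboron aldolate 9 (not isolated)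
Conditions: 7, Bu2BOTf, Et3N, CH2Cl2, 0 °C; then 6, −78 → 0 °C; then pH 7 buffer, MeOH, 30% H2O2, 0 °C
Reagents that add atoms: none
Why: Evans syn-aldol reaction, in which the Z-boron enolate reacts through a closed six-membered chair transition state on the face away from the benzyl group of the auxiliary; this sets C2 as (S) (kept to the end) and C3 as (R) (inverted in step 10).

Step 5
Reactants: 10 aldol adduct
Product: 11 (2R,3R)-2-methyl-5-[(4S)-2,2,4-trimethyl-1,3-dioxolan-4-yl]pentane-1,3-diol
Conditions: LiBH4, MeOH (1 equiv), THF, 0 °C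
Reagents that add atoms: none
Why: Reductive cleavage of the N-acyl oxazolidinone by LiBH4 (hydride attack at the exocyclic carbonyl) gives the C1 alcohol without touching C2 or C3; the descriptor at C2 changes to (R) only through CIP priorities.

Step 6
Reactants: 11 (2R,3R)-1,3-diol
Product: 12 (2R,3R)-1-[(tert-butyldiphenylsilyl)oxy]-2-methyl-5-[(4S)-2,2,4-trimethyl-1,3-dioxolan-4-yl]pentan-3-ol
Conditions: TBDPSCl, imidazole, CH2Cl2, 0 °C → rt
Reagents that add atoms: tert-butyl(chloro)diphenylsilane CC(C)(C)[Si](Cl)(c1ccccc1)c1ccccc1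
Why: Silylation with a bulky chlorosilane is selective for the primary over the secondary hydroxyl.

Step 7
Reactants: 12 C1 silyl ether
Product: 13 (2R,3R)-1-[(tert-butyldiphenylsilyl)oxy]-2-methyl-5-[(4S)-2,2,4-trimethyl-1,3-dioxolan-4-yl]pentan-3-yl methanesulfonate
Conditions: MsCl, Et3N, CH2Cl2, 0 °C
Reagents that add atoms: methanesulfonyl chloride CS(Cl)(=O)=O
Why: O-Sulfonylation of the secondary alcohol (retention, only the O–S bond is formed) makes C3 an electrophile and removes its nucleophilic hydroxyl before any oxirane is present.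

Step 8
Reactants: 13 acetonide mesylate
Product: 14 (2R,3R,6S)-1-[(tert-butyldiphenylsilyl)oxy]-6,7-dihydroxy-2,6-dimethylheptan-3-yl methanesulfonate
Conditions: PPTS (0.2 equiv), MeOH, rt
Reagents that add atoms: none
Why: Acid-catalysed transketalisation to methanol removes the acetonide under conditions that spare the primary TBDPS ether and the secondary mesylate.

Step 9
Reactants: 14 diol mesylate
Product: 16 (2R,3R)-1-[(tert-butyldiphenylsilyl)oxy]-2-methyl-5-[(2S)-2-methyloxiran-2-yl]pentan-3-yl methanesulfonate, via primary tosylate 15 (not isolated)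
Conditions: TsCl, Et3N, DMAP (cat.), CH2Cl2, 0 °C → rt; then K2CO3, MeOH, 0 °C
Reagents that add atoms: none
Why: Selective tosylation of the primary hydroxyl (the tertiary one does not react) followed by Williamson-type 3-exo-tet closure by the tertiary alkoxide rebuilds the oxirane; the tertiary C6–O bond is never broken, so C6 keeps its chiral-pool configuration and the oxirane is (S).

Step 10
Reactants: 16 epoxy mesylate
Product: 17 tert-butyl{[(2R,3S)-3-hydroperoxy-2-methyl-5-[(2S)-2-methyloxiran-2-yl]pentyl]oxy}diphenylsilane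
Conditions: 30% aq. H2O2 (30 equiv), KOH (3 equiv), MeOH/THF, 0 °C → rt
Reagents that add atoms: hydrogen peroxide OO
Why: SN2 perhydrolysis of a secondary sulfonate, in which the hydroperoxide anion (an alpha-effect nucleophile of low basicity, buffered by the excess H2O2) displaces the mesylate with inversion and sets C3 as (S); the oxirane is stable to base.

Step 11
Reactants: 17 hydroperoxy epoxide
Product: 18 {(3R,6S)-6-[(2R)-1-[(tert-butyldiphenylsilyl)oxy]propan-2-yl]-3-methyl-1,2-dioxan-3-yl}methanol (in target numbering: C6 (R) bears CH3 and CH2OH, C3 (S) bears the side chain)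
Conditions: CSA (10 mol%), CH2Cl2, −20 → 0 °C
Reagents that add atoms: none
Why: Protonation of the oxirane oxygen lengthens the C6–O bond at the cation-stabilising tertiary carbon, and the terminal oxygen of the C3 hydroperoxide attacks C6 from the side opposite the departing oxygen, forming O1–C6 and releasing C7 as CH2OH. The closest known reaction type is the acid-catalysed cyclisation of hydroperoxy epoxides to 1,2-dioxanes, the intramolecular form of acid-catalysed epoxide perhydrolysis at the more substituted carbon. The 1,2-dioxane closes in a 6-exo-tet mode through a chair-like transition state with the C3 side chain equatorial. C6 is the only new stereocentre and is set by the (S) configuration of the chiral-pool oxirane, transferred with inversion; C2 and C3 are not touched. The step needs attack at C6 rather than at C7 (7-endo) and substitution ahead of ionisation or hydride shift; the methyl and alkyl groups on C6, the six-membered exo geometry, the non-nucleophilic solvent and a sub-stoichiometric sulfonic acid at low temperature should secure this.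

Step 12
Reactants: 18 dioxanyl methanol
Product: 19 (3R,6S)-6-[(2R)-1-[(tert-butyldiphenylsilyl)oxy]propan-2-yl]-3-methyl-1,2-dioxane-3-carbaldehyde
Conditions: Dess–Martin periodinane, CH2Cl2, 0 °C → rt
Reagents that add atoms: none
Why: Dess–Martin oxidation of the primary alcohol gives the C7 aldehyde, which has no alpha hydrogen (C6 is quaternary) and so cannot epimerise; the O–O bond is inert to the oxidant and the aldehyde is used at once.

Step 13
Reactants: 20 (2E,6E)-farnesyl bromide
Product: 21 [(2E,6E)-3,7,11-trimethyldodeca-2,6,10-trien-1-yl]triphenylphosphonium bromide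
Conditions: PPh3, toluene, rt, dark
Reagents that add atoms: triphenylphosphine c1ccc(cc1)P(c1ccccc1)c1ccccc1
Why: SN2 quaternisation of the phosphine by the primary allylic bromide gives the salt with the E double bonds unchanged.

Step 14
Reactants: 19 C7 aldehyde; 21 farnesyl phosphonium bromide
Product: 23 tert-butyl{[(2R)-2-{(3S,6R)-6-methyl-6-[(3E,7E)-4,8,12-trimethyltrideca-1,3,7,11-tetraen-1-yl]-1,2-dioxan-3-yl}propyl]oxy}diphenylsilane (C7=C8 as E/Z mixture), via farnesylidene ylide 22 (not isolated)
Conditions: 21, KN(SiMe3)2, THF, −78 → 0 °C; then 19, −78 → 0 °C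
Reagents that add atoms: none
Why: Wittig olefination with the semi-stabilised allylic ylide under salt-free conditions forms C7=C8 (its geometry is irrelevant because it is reduced next) and brings in C9=C10 with its E geometry; the dialkyl peroxide should tolerate the ylide at low temperature.

Step 15
Reactants: 23 diene
Product: 24 tert-butyl{[(2R)-2-{(3S,6S)-6-methyl-6-[(3E,7E)-4,8,12-trimethyltrideca-3,7,11-trien-1-yl]-1,2-dioxan-3-yl}propyl]oxy}diphenylsilane
Conditions: KO2CN=NCO2K, AcOH, MeOH/CH2Cl2, 0 °C → rt, added in portions until the diene is consumed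
Reagents that add atoms: none
Why: Diimide reduction (concerted syn transfer of H2) should take the 1,2-disubstituted C7=C8 bond, activated as part of the diene, ahead of the trisubstituted C9=C10, C13=C14 and C17=C18 bonds, and it leaves the O–O bond intact where metal-catalysed hydrogenation would cleave it; no stereocentre is formed.

Step 16
Reactants: 24 silyl ether
Product: 25 (2R)-2-{(3S,6S)-6-methyl-6-[(3E,7E)-4,8,12-trimethyltrideca-3,7,11-trien-1-yl]-1,2-dioxan-3-yl}propan-1-ol
Conditions: Bu4NF, AcOH (1:1), THF, 0 °C → rt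
Reagents that add atoms: none
Why: Fluoride-mediated desilylation frees the C1 alcohol, and buffering with acetic acid suppresses base-induced (Kornblum–DeLaMare-type) opening of the dioxane at C3–H.

Step 17
Reactants: 25 primary alcohol
Product: 27 (2S)-2-{(3S,6S)-6-methyl-6-[(3E,7E)-4,8,12-trimethyltrideca-3,7,11-trien-1-yl]-1,2-dioxan-3-yl}propanoic acid, via aldehyde 26 (not isolated)
Conditions: TEMPO (cat.), PhI(OAc)2, MeCN/pH 7 buffer, 0 °C → rt
Reagents that add atoms: water O
Why: Oxoammonium-mediated (TEMPO/PhI(OAc)2) oxidation takes the primary alcohol through the aldehyde hydrate to the acid under near-neutral conditions, so C2 should not epimerise and the peroxide and trisubstituted alkenes are left alone.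

**Compound list**
1 | (R)-2-methylglycidol, [(2R)-2-methyloxiran-2-yl]methanol | C[C@]1(CO1)CO | starting material
2 | allylmagnesium bromide | C=CC[Mg]Br | starting material
3 | (2S)-2-methylhex-5-ene-1,2-diol | C[C@@](O)(CO)CCC=C | intermediate
4 | (4S)-4-(but-3-en-1-yl)-2,2,4-trimethyl-1,3-dioxolane | C[C@@]1(COC(C)(C)O1)CCC=C | intermediate
5 | secondary ozonide of 4 (3-substituted 1,2,4-trioxolane, formed in the flask) | C[C@@]1(COC(C)(C)O1)CCC1OCOO1 | intermediate
6 | 3-[(4S)-2,2,4-trimethyl-1,3-dioxolan-4-yl]propanal | C[C@@]1(COC(C)(C)O1)CCC=O | intermediate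
7 | (S)-4-benzyl-3-propanoyl-1,3-oxazolidin-2-one | CCC(=O)N1[C@@H](Cc2ccccc2)COC1=O | starting material
8 | Z-dibutylboron enolate of 7 (formed in the flask) | C/C=C(\OB(CCCC)CCCC)N1[C@@H](Cc2ccccc2)COC1=O | intermediate
9 | dibutylboron aldolate of 10 (formed in the flask) | C[C@@]1(COC(C)(C)O1)CC[C@@H](OB(CCCC)CCCC)[C@H](C)C(=O)N1[C@@H](Cc2ccccc2)COC1=O | intermediate
10 | (4S)-4-benzyl-3-{(2S,3R)-3-hydroxy-2-methyl-5-[(4S)-2,2,4-trimethyl-1,3-dioxolan-4-yl]pentanoyl}-1,3-oxazolidin-2-one | C[C@@]1(COC(C)(C)O1)CC[C@@H](O)[C@H](C)C(=O)N1[C@@H](Cc2ccccc2)COC1=O | intermediate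
11 | (2R,3R)-2-methyl-5-[(4S)-2,2,4-trimethyl-1,3-dioxolan-4-yl]pentane-1,3-diol | C[C@@]1(COC(C)(C)O1)CC[C@@H](O)[C@H](C)CO | intermediate
12 | (2R,3R)-1-[(tert-butyldiphenylsilyl)oxy]-2-methyl-5-[(4S)-2,2,4-trimethyl-1,3-dioxolan-4-yl]pentan-3-ol | C[C@@]1(COC(C)(C)O1)CC[C@@H](O)[C@H](C)CO[Si](c1ccccc1)(c1ccccc1)C(C)(C)C | intermediate
13 | (2R,3R)-1-[(tert-butyldiphenylsilyl)oxy]-2-methyl-5-[(4S)-2,2,4-trimethyl-1,3-dioxolan-4-yl]pentan-3-yl methanesulfonate | C[C@@]1(COC(C)(C)O1)CC[C@@H](OS(C)(=O)=O)[C@H](C)CO[Si](c1ccccc1)(c1ccccc1)C(C)(C)C | intermediate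
14 | (2R,3R,6S)-1-[(tert-butyldiphenylsilyl)oxy]-6,7-dihydroxy-2,6-dimethylheptan-3-yl methanesulfonate | C[C@@](O)(CO)CC[C@@H](OS(C)(=O)=O)[C@H](C)CO[Si](c1ccccc1)(c1ccccc1)C(C)(C)C | intermediate
15 | C7 primary 4-methylbenzenesulfonate of 14 (formed in the flask) | C[C@@](O)(COS(=O)(=O)c1ccc(C)cc1)CC[C@@H](OS(C)(=O)=O)[C@H](C)CO[Si](c1ccccc1)(c1ccccc1)C(C)(C)C | intermediate
16 | (2R,3R)-1-[(tert-butyldiphenylsilyl)oxy]-2-methyl-5-[(2S)-2-methyloxiran-2-yl]pentan-3-yl methanesulfonate | C[C@@]1(CO1)CC[C@@H](OS(C)(=O)=O)[C@H](C)CO[Si](c1ccccc1)(c1ccccc1)C(C)(C)C | intermediate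
17 | tert-butyl{[(2R,3S)-3-hydroperoxy-2-methyl-5-[(2S)-2-methyloxiran-2-yl]pentyl]oxy}diphenylsilane | C[C@@]1(CO1)CC[C@H](OO)[C@H](C)CO[Si](c1ccccc1)(c1ccccc1)C(C)(C)C | intermediate
18 | {(3R,6S)-6-[(2R)-1-[(tert-butyldiphenylsilyl)oxy]propan-2-yl]-3-methyl-1,2-dioxan-3-yl}methanol | OC[C@@]1(C)CC[C@@H]([C@H](C)CO[Si](c2ccccc2)(c2ccccc2)C(C)(C)C)OO1 | intermediate
19 | (3R,6S)-6-[(2R)-1-[(tert-butyldiphenylsilyl)oxy]propan-2-yl]-3-methyl-1,2-dioxane-3-carbaldehyde | O=C[C@@]1(C)CC[C@@H]([C@H](C)CO[Si](c2ccccc2)(c2ccccc2)C(C)(C)C)OO1 | intermediate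
20 | (2E,6E)-farnesyl bromide | CC(C)=CCC/C(C)=C/CC/C(C)=C/CBr | starting material
21 | [(2E,6E)-3,7,11-trimethyldodeca-2,6,10-trien-1-yl]triphenylphosphonium bromide | CC(C)=CCC/C(C)=C/CC/C(C)=C/C[P+](c1ccccc1)(c1ccccc1)c1ccccc1.[Br-] | intermediate
22 | farnesylidene(triphenyl)phosphorane (formed in the flask) | CC(C)=CCC/C(C)=C/CC/C(C)=C/C=P(c1ccccc1)(c1ccccc1)c1ccccc1 | intermediate
23 | tert-butyl{[(2R)-2-{(3S,6R)-6-methyl-6-[(3E,7E)-4,8,12-trimethyltrideca-1,3,7,11-tetraen-1-yl]-1,2-dioxan-3-yl}propyl]oxy}diphenylsilane (C7=C8 E/Z mixture) | CC(C)=CCC/C(C)=C/CC/C(C)=C/C=C[C@@]1(C)CC[C@@H]([C@H](C)CO[Si](c2ccccc2)(c2ccccc2)C(C)(C)C)OO1 | intermediate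
24 | tert-butyl{[(2R)-2-{(3S,6S)-6-methyl-6-[(3E,7E)-4,8,12-trimethyltrideca-3,7,11-trien-1-yl]-1,2-dioxan-3-yl}propyl]oxy}diphenylsilane | CC(C)=CCC/C(C)=C/CC/C(C)=C/CC[C@@]1(C)CC[C@@H]([C@H](C)CO[Si](c2ccccc2)(c2ccccc2)C(C)(C)C)OO1 | intermediate
25 | (2R)-2-{(3S,6S)-6-methyl-6-[(3E,7E)-4,8,12-trimethyltrideca-3,7,11-trien-1-yl]-1,2-dioxan-3-yl}propan-1-ol | CC(C)=CCC/C(C)=C/CC/C(C)=C/CC[C@@]1(C)CC[C@@H]([C@H](C)CO)OO1 | intermediate
26 | (2S)-2-{(3S,6S)-6-methyl-6-[(3E,7E)-4,8,12-trimethyltrideca-3,7,11-trien-1-yl]-1,2-dioxan-3-yl}propanal (formed in the flask) | CC(C)=CCC/C(C)=C/CC/C(C)=C/CC[C@@]1(C)CC[C@@H]([C@H](C)C=O)OO1 | intermediate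
27 | (2S)-2-{(3S,6S)-6-methyl-6-[(3E,7E)-4,8,12-trimethyltrideca-3,7,11-trien-1-yl]-1,2-dioxan-3-yl}propanoic acid (CNP0179915.1) | CC(C)=CCC/C(C)=C/CC/C(C)=C/CC[C@@]1(C)CC[C@@H]([C@H](C)C(=O)O)OO1 | target

**Step count**
Total: 17 steps. Longest linear sequence: 16 steps (steps 1–12 and 14–17; step 13 is the side branch).

**Steps most likely to fail**

Step 10 (perhydrolysis at C3). Substitution at the β-branched secondary carbon may be slow in the protic medium, so that E2 loss of the mesylate, base-induced breakdown of the secondary hydroperoxide once formed, or cleavage of the silyl ether overtakes it. The fallback uses a protected peroxide nucleophile in a dipolar aprotic solvent and removes the mask in the ring-closing flask. It sets out from 16. 2-Methoxyprop-2-yl hydroperoxide F1 (not commercial; prepared by ozonolysis of 2,3-dimethylbut-2-ene in MeOH) with CsOH·H2O in DMF at 0 °C → rt should displace the mesylate with inversion to give tert-butyl{[(2R,3S)-3-[(2-methoxypropan-2-yl)peroxy]-2-methyl-5-[(2S)-2-methyloxiran-2-yl]pentyl]oxy}diphenylsilane F2, whose peroxide carries no acidic hydrogen. F2 is then exposed to CSA (10 mol%) and MeOH (3 equiv) in CH2Cl2 at −20 → 0 °C, where transketalisation frees 17 in the flask and the oxirane opening of step 11 follows. The fallback comes back to the route at 18.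

Step 11 (key ring closure). The protonated oxirane may ionise to an open tertiary cation faster than the hydroperoxide closes the ring, leading to loss of configuration at C6, hydride shift to the C7 aldehyde (Meinwald rearrangement) or capture by the sulfonate counter-ion. The fallback makes the two C–O bonds in the opposite order. It sets out from 16. Ethereal H2O2 in large excess with H3PMo12O40 (cat.) in Et2O at rt should open the oxirane at C6 with inversion to (2R,3R,6R)-1-[(tert-butyldiphenylsilyl)oxy]-6-hydroperoxy-7-hydroxy-2,6-dimethylheptan-3-yl methanesulfonate F3. KOtBu in THF at 0 °C then closes the dioxane by intramolecular SN2 (6-exo-tet) of the peroxide anion on the C3 mesylate, again with inversion. Both centres are inverted once, as in the main route, so the same stereoisomer results. The fallback comes back to the route at 18.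

Step 14 (Wittig olefination). The delocalised allylic ylide may equilibrate and erode the C9=C10 E geometry, react through its γ-carbon, or act as a base on the fragile α-peroxy aldehyde. The fallback is a sulfone-based olefination. It sets out from 20. 1-Phenyl-1H-tetrazole-5-thiol with K2CO3 in acetone gives 5-{[(2E,6E)-3,7,11-trimethyldodeca-2,6,10-trien-1-yl]sulfanyl}-1-phenyl-1H-tetrazole F4. Oxidation with (NH4)6Mo7O24·4H2O (cat.) and 30% H2O2 in EtOH at 0 °C → rt gives 5-{[(2E,6E)-3,7,11-trimethyldodeca-2,6,10-trien-1-yl]sulfonyl}-1-phenyl-1H-tetrazole F5 without touching the alkenes. KN(SiMe3)2 is then added to F5 and 19 together in THF at −78 °C (Julia–Kocienski olefination); the anion is localised on the sulfonyl carbon, so C9=C10 keeps its geometry and the aldehyde does not meet free base. The fallback comes back to the route at diene 23.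

**Further compounds**
F1 | step 10 | 2-methoxyprop-2-yl hydroperoxide | COC(C)(C)OO
F2 | step 10 | tert-butyl{[(2R,3S)-3-[(2-methoxypropan-2-yl)peroxy]-2-methyl-5-[(2S)-2-methyloxiran-2-yl]pentyl]oxy}diphenylsilane | C[C@@]1(CO1)CC[C@H](OOC(C)(C)OC)[C@H](C)CO[Si](c1ccccc1)(c1ccccc1)C(C)(C)C
F3 | step 11 | (2R,3R,6R)-1-[(tert-butyldiphenylsilyl)oxy]-6-hydroperoxy-7-hydroxy-2,6-dimethylheptan-3-yl methanesulfonate | C[C@](OO)(CO)CC[C@@H](OS(C)(=O)=O)[C@H](C)CO[Si](c1ccccc1)(c1ccccc1)C(C)(C)C
F4 | step 14 | 5-{[(2E,6E)-3,7,11-trimethyldodeca-2,6,10-trien-1-yl]sulfanyl}-1-phenyl-1H-tetrazole | CC(C)=CCC/C(C)=C/CC/C(C)=C/CSc1nnnn1-c1ccccc1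
F5 | step 14 | 5-{[(2E,6E)-3,7,11-trimethyldodeca-2,6,10-trien-1-yl]sulfonyl}-1-phenyl-1H-tetrazole | CC(C)=CCC/C(C)=C/CC/C(C)=C/CS(=O)(=O)c1nnnn1-c1ccccc1
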